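**Assumption:** the target has no stereocentre and no stereogenic double bond, so there is no enantiomer to select; the SMILES is taken as the complete structure.

**Retrosynthetic overview**
- No ring is built: ring A comes from 5-bromoresorcinol and ring B from orsellinic acid. The last operations are only carbonyl reduction and desilylation.
- Key C–C disconnection: the CH2OH carbon meta to both oxygens of ring A is cut to an aryl bromide plus the hydroxymethyl anion equivalent Bu3SnCH2OH, and is made late, on the assembled depside.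
- Depside C–O bond: chelation-controlled acylation of the para-OH of 6-bromo-2,4-dihydroxy-3-prenylbenzaldehyde with bis-silylated orsellinoyl chloride.
- Prenyl C–C bond: C-alkylation between the two phenols. The second CH2OH carbon comes from Vilsmeier formylation of 5-bromoresorcinol.

**Route**

Step 1
Reactants: 1 5-bromobenzene-1,3-diol
Product: 3 2-bromo-4,6-dihydroxybenzaldehyde, via aryl iminium chloride 2 (not isolated)
Conditions: (COCl)2, DMF, MeCN, −15 °C to rt; then H2O, 50 °C
Reagents that add atoms: N,N-dimethylformamide CN(C)C=O; water O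
Why: Vilsmeier–Haack formylation, in which the chloroiminium ion attacks the resorcinol carbon para to one OH and ortho to the other (the site resorcinol and orcinol also use), and the precipitated iminium salt is hydrolysed to the aldehyde.

Step 2
Reactants: 3 2-bromo-4,6-dihydroxybenzaldehyde
Product: 4 6-bromo-2,4-dihydroxy-3-(3-methylbut-2-en-1-yl)benzaldehyde
Conditions: prenyl bromide (1.1 equiv), aq. KOH (10%), 0 °C to rt
Reagents that add atoms: prenyl bromide (1-bromo-3-methylbut-2-ene) CC(C)=CCBr
Why: C-alkylation of the ambident phenoxide in water, which goes to the doubly activated carbon between the two oxygens because the only other activated carbon is flanked by bromine; a modest yield (about 25–40%) is expected, as usual for 2,4-dihydroxybenzaldehydes, and is accepted at this early, cheap stage.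

Step 3
Reactants: 5 2,4-dihydroxy-6-methylbenzoic acid (orsellinic acid)
Product: 6 tert-butyldimethylsilyl 2,4-bis[(tert-butyldimethylsilyl)oxy]-6-methylbenzoate
Conditions: TBSCl (3.5 equiv), imidazole (7 equiv), DMF, 40 °C
Reagents that add atoms: tert-butyldimethylsilyl chloride CC(C)(C)[Si](C)(C)Cl
Why: exhaustive O-silylation, in which the two aryl silyl ethers block self-acylation of the resorcylate and the silyl ester serves as a latent acid chloride.

Step 4
Reactants: 6 tert-butyldimethylsilyl 2,4-bis[(tert-butyldimethylsilyl)oxy]-6-methylbenzoate; 4 6-bromo-2,4-dihydroxy-3-(3-methylbut-2-en-1-yl)benzaldehyde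
Product: 8 5-bromo-4-formyl-3-hydroxy-2-(3-methylbut-2-en-1-yl)phenyl 2,4-bis[(tert-butyldimethylsilyl)oxy]-6-methylbenzoate, via acid chloride 7 (not isolated)
Conditions: (COCl)2, DMF (cat.), CH2Cl2, 0 °C to rt, evaporate; then 4 (1.0 equiv), Et3N, DMAP (cat.), CH2Cl2, 0 °C to rt
Reagents that add atoms: none
Why: the silyl ester is converted directly to the acid chloride under neutral conditions (Vilsmeier-type activation), and nucleophilic acyl substitution then takes place only at the more acidic para-OH, because the ortho-OH is locked in a hydrogen bond to the formyl group and flanked on both sides.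

Step 5
Reactants: 8 5-bromo-4-formyl-3-hydroxy-2-(3-methylbut-2-en-1-yl)phenyl 2,4-bis[(tert-butyldimethylsilyl)oxy]-6-methylbenzoate
Product: 9 4-formyl-3-hydroxy-5-(hydroxymethyl)-2-(3-methylbut-2-en-1-yl)phenyl 2,4-bis[(tert-butyldimethylsilyl)oxy]-6-methylbenzoate (in equilibrium with its cyclic lactol)
Conditions: Bu3SnCH2OH (1.5 equiv), Pd(PPh3)4 (10 mol %), 1,4-dioxane, 90 °C
Reagents that add atoms: (tributylstannyl)methanol CCCC[Sn](CCCC)(CCCC)CO
Why: Migita–Kosugi–Stille coupling in which the stannane acts as a hydroxymethyl anion equivalent (a nucleophilic carbinol carbon, the reverse of formaldehyde) toward the electrophilic C–Br carbon, which lies meta to both oxygens where electrophilic formylation cannot reach; oxidative addition is helped by the ortho formyl group, the oxygen-bearing CH2 transfers from tin faster than butyl, and the neutral conditions spare the aryl ester, silyl ethers, aldehyde and prenyl group.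

Step 6
Reactants: 9 4-formyl-3-hydroxy-5-(hydroxymethyl)-2-(3-methylbut-2-en-1-yl)phenyl 2,4-bis[(tert-butyldimethylsilyl)oxy]-6-methylbenzoate
Product: 11 3-hydroxy-4,5-bis(hydroxymethyl)-2-(3-methylbut-2-en-1-yl)phenyl 2,4-dihydroxy-6-methylbenzoate, via bis-silyl diol 10 (not isolated)
Conditions: NaBH4, THF/MeOH (4:1), 0 °C, 15 min; then AcOH, Bu4NF, THF, 0 °C to rt
Reagents that add atoms: none
Why: borohydride reduction of the hydroxy aldehyde (or its lactol) is much faster than attack on the doubly ortho-substituted, electron-rich aryl ester, and fluoride desilylation of the two aryl silyl ethers buffered with acetic acid then frees the orsellinate phenols without cleaving the ester or cyclising the prenyl phenol.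

**Compound list**
1 | 5-bromobenzene-1,3-diol | Oc1cc(O)cc(Br)c1 | starting material
2 | (2-bromo-4,6-dihydroxybenzylidene)dimethyliminium chloride | C[N+](C)=Cc1c(O)cc(O)cc1Br.[Cl-] | intermediate (not isolated)
3 | 2-bromo-4,6-dihydroxybenzaldehyde | O=Cc1c(O)cc(O)cc1Br | intermediate
4 | 6-bromo-2,4-dihydroxy-3-(3-methylbut-2-en-1-yl)benzaldehyde | O=Cc1c(O)c(CC=C(C)C)c(O)cc1Br | intermediate
5 | 2,4-dihydroxy-6-methylbenzoic acid (orsellinic acid) | Cc1cc(O)cc(O)c1C(=O)O | starting material
6 | tert-butyldimethylsilyl 2,4-bis[(tert-butyldimethylsilyl)oxy]-6-methylbenzoate | Cc1cc(O[Si](C)(C)C(C)(C)C)cc(O[Si](C)(C)C(C)(C)C)c1C(=O)O[Si](C)(C)C(C)(C)C | intermediate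
7 | 2,4-bis[(tert-butyldimethylsilyl)oxy]-6-methylbenzoyl chloride | Cc1cc(O[Si](C)(C)C(C)(C)C)cc(O[Si](C)(C)C(C)(C)C)c1C(Cl)=O | intermediate (not isolated)
8 | 5-bromo-4-formyl-3-hydroxy-2-(3-methylbut-2-en-1-yl)phenyl 2,4-bis[(tert-butyldimethylsilyl)oxy]-6-methylbenzoate | O=Cc1c(O)c(CC=C(C)C)c(OC(=O)c2c(C)cc(O[Si](C)(C)C(C)(C)C)cc2O[Si](C)(C)C(C)(C)C)cc1Br | intermediate
9 | 4-formyl-3-hydroxy-5-(hydroxymethyl)-2-(3-methylbut-2-en-1-yl)phenyl 2,4-bis[(tert-butyldimethylsilyl)oxy]-6-methylbenzoate | O=Cc1c(O)c(CC=C(C)C)c(OC(=O)c2c(C)cc(O[Si](C)(C)C(C)(C)C)cc2O[Si](C)(C)C(C)(C)C)cc1CO | intermediate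
10 | 3-hydroxy-4,5-bis(hydroxymethyl)-2-(3-methylbut-2-en-1-yl)phenyl 2,4-bis[(tert-butyldimethylsilyl)oxy]-6-methylbenzoate | OCc1c(O)c(CC=C(C)C)c(OC(=O)c2c(C)cc(O[Si](C)(C)C(C)(C)C)cc2O[Si](C)(C)C(C)(C)C)cc1CO | intermediate (not isolated)
11 | 3-hydroxy-4,5-bis(hydroxymethyl)-2-(3-methylbut-2-en-1-yl)phenyl 2,4-dihydroxy-6-methylbenzoate | CC(C)=CCc1c(OC(=O)c2c(C)cc(O)cc2O)cc(CO)c(CO)c1O | target

**Totals**
Total step count: 6. Longest linear sequence: 5 steps (steps 1, 2, 4, 5, 6 from compound 1).

**Steps most likely to fail, with fallbacks**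

Step 2 (C-prenylation: low yield, with O-alkylation and double alkylation competing). The fallback sets out from 3 and comes back at 4. The more acidic para-OH of 3 is alkylated with 3-chloro-3-methylbut-1-yne (DBU, cat. CuCl2, MeCN, 0 °C) to give 2-bromo-6-hydroxy-4-[(2-methylbut-3-yn-2-yl)oxy]benzaldehyde F1. Semi-hydrogenation (H2, Pd/CaCO3 poisoned with Pb(OAc)2, quinoline, EtOAc) gives 2-bromo-6-hydroxy-4-[(2-methylbut-3-en-2-yl)oxy]benzaldehyde F2. Heating F2 (xylene, 130–140 °C) brings about an aromatic Claisen rearrangement, which places a normal prenyl group on the carbon between the two oxygens (bond fixation by the chelated ortho-hydroxy aldehyde) and gives 4.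

Step 5 (Stille hydroxymethylation: slow transmetalation, protodebromination, or palladium-mediated oxidation of the lactol to a phthalide). The fallback sets out from 4 and comes back at 9. The same reversed-polarity carbon is introduced earlier and with boron instead of tin. Compound 4 is coupled with potassium (acetoxymethyl)trifluoroborate (Pd(dba)2, RuPhos, Na2CO3, dioxane/H2O, 100 °C; the acetate is cleaved in the flask) to give 2,4-dihydroxy-6-(hydroxymethyl)-3-(3-methylbut-2-en-1-yl)benzaldehyde F3. Its para-phenoxide is then acylated selectively over the neutral benzylic or lactol hydroxyl with acid chloride 7 (1.0 equiv, Et3N, CH2Cl2, −20 °C) to give 9.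

Step 6 (hydride and fluoride in the presence of the aryl ester). The fallback sets out from 4 and comes back at 11. The carbonyl is reduced before the ester exists, and regiocontrol comes from a ketal instead of chelation.
- Compound 4 is reduced (NaBH4, MeOH, 0 °C) to 5-bromo-4-(hydroxymethyl)-2-(3-methylbut-2-en-1-yl)benzene-1,3-diol F4.
- The salicyl alcohol unit is tied up (2,2-dimethoxypropane, PPTS, acetone) as 5-bromo-2,2-dimethyl-8-(3-methylbut-2-en-1-yl)-4H-1,3-benzodioxin-7-ol F5.
- The one remaining phenol is acylated with 7 (Et3N, DMAP, CH2Cl2) to give 5-bromo-2,2-dimethyl-8-(3-methylbut-2-en-1-yl)-4H-1,3-benzodioxin-7-yl 2,4-bis[(tert-butyldimethylsilyl)oxy]-6-methylbenzoate F6.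
- Coupling with Bu3SnCH2OH (Pd(OAc)2, XPhos, dioxane, 100 °C) gives 5-(hydroxymethyl)-2,2-dimethyl-8-(3-methylbut-2-en-1-yl)-4H-1,3-benzodioxin-7-yl 2,4-bis[(tert-butyldimethylsilyl)oxy]-6-methylbenzoate F7.
- Aqueous HF in MeCN (0 °C to rt) removes the ketal and both silyl groups to give 11.

**Further compounds**
F1 | step 2 | 2-bromo-6-hydroxy-4-[(2-methylbut-3-yn-2-yl)oxy]benzaldehyde | O=Cc1c(O)cc(OC(C)(C)C#C)cc1Br
F2 | step 2 | 2-bromo-6-hydroxy-4-[(2-methylbut-3-en-2-yl)oxy]benzaldehyde | O=Cc1c(O)cc(OC(C)(C)C=C)cc1Br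
F3 | step 5 | 2,4-dihydroxy-6-(hydroxymethyl)-3-(3-methylbut-2-en-1-yl)benzaldehyde | O=Cc1c(O)c(CC=C(C)C)c(O)cc1CO
F4 | step 6 | 5-bromo-4-(hydroxymethyl)-2-(3-methylbut-2-en-1-yl)benzene-1,3-diol | OCc1c(O)c(CC=C(C)C)c(O)cc1Br
F5 | step 6 | 5-bromo-2,2-dimethyl-8-(3-methylbut-2-en-1-yl)-4H-1,3-benzodioxin-7-ol | CC1(C)OCc2c(Br)cc(O)c(CC=C(C)C)c2O1
F6 | step 6 | 5-bromo-2,2-dimethyl-8-(3-methylbut-2-en-1-yl)-4H-1,3-benzodioxin-7-yl 2,4-bis[(tert-butyldimethylsilyl)oxy]-6-methylbenzoate | CC1(C)OCc2c(Br)cc(OC(=O)c3c(C)cc(O[Si](C)(C)C(C)(C)C)cc3O[Si](C)(C)C(C)(C)C)c(CC=C(C)C)c2O1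
F7 | step 6 | 5-(hydroxymethyl)-2,2-dimethyl-8-(3-methylbut-2-en-1-yl)-4H-1,3-benzodioxin-7-yl 2,4-bis[(tert-butyldimethylsilyl)oxy]-6-methylbenzoate | CC1(C)OCc2c(CO)cc(OC(=O)c3c(C)cc(O[Si](C)(C)C(C)(C)C)cc3O[Si](C)(C)C(C)(C)C)c(CC=C(C)C)c2O1
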